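Which flask keeps the most J among J and E after 8.0 min, and at what share (the selectivity)? The recipes, earlier runs and questions are these.

| flask | Q | Z | temperature | remark | time |
|---|---|---|---|---|---|
| zeta | 0.13 M | 20 µM | −5 °C | run made earlier |  |
| theta | 0.30 M | 20 µM | 15 °C | run made earlier |  |
| east | 0.20 M | 20 µM | 15 °C |  | 8.0 min |
| north-east | 0.20 M | 20 µM | 30 °C |  | 8.0 min |
| north | 0.20 M | 20 µM | 0 °C |  | 8.0 min |

| run | time / min | J / % | E / % |
|---|---|---|---|
| zeta | 2.50 | 72 | 0 |
| zeta | 4.00 | 94 | 0 |
| zeta | 5.00 | 95 | 0 |
| zeta | 10.0 | 99 | 0 |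
| zeta | 15.0 | 96 | 3 |
| zeta | 25.0 | 100 | 3 |
| theta | 0.667 | 72 | 2 |
| theta | 2.00 | 92 | 3 |
| theta | 3.00 | 93 | 2 |
| theta | 5.00 | 93 | 4 |
| theta | 8.00 | 89 | 12 |
| theta | 10.0 | 89 | 10 |

(each reading ± 2 percentage points)

1. which flask leads in share of J in all that became J or E ("all alike" within 1.5 percentage points) (east / north-east / north / all alike)
2. share of J in all that became J or E, east
3. share of J in all that became J or E, north-east
4. share of J in all that became J or E, north

- percentages count the Q that a species holds: one G counts as two
- steps thought possible: Z -> D; D -> L; J -> E; 2 Q -> G; Q + D -> J + D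

I build the flask up one step at a time. With Q + D -> J + D by itself, what forms is J, and the share stands at 100 %. Now I add J -> E, a first-order loss with constant k. The lifetime of J is 1/k, and for J that stands from the start the share after n = kt lifetimes is exp(−n), so I count lifetimes. The zeta run's last reading, J 100 % and E 3 %, gives 0.00118 min⁻¹ at −5 °C. The theta run's last reading, J 89 % and E 10 %, gives 0.0106 min⁻¹ at 15 °C. The factor by which the count of lifetimes in a fixed time grows across that temperature step is 9.01. It is a rough reading: the zeta E reading of 3 % carries a scatter of 2 percentage points. I assume the same factor for each equal step of temperature.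

In the theta run J reaches 72 % by 0.667 min, which is much shorter than the flask time, so as a rough estimate I count the whole 8.0 min for east. That makes 0.0852 lifetimes and a share of 91.8 % in east. The factor then gives north-east 0.443 lifetimes and 64.2 %, and north 0.0164 lifetimes and 98.4 %.

Then I add the rest. G counts as neither J nor E, so I add nothing to n for it. Z -> D and D -> L change the amount of D, and I leave them out of n.

The forecast puts north in the lead, with 98.5 % there, 92 % in east and 69 % in north-east. Its ground is: “The share is therefore set by first-order J → E during the remaining time”. We part at north-east, where its figure stands above mine.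

The flask puts north in the lead at 98.7 %, with east at 91.0 % and north-east at 59.9 %, which is 9.1 points below the forecast. Starting from the zeta run at the time of its last reading and keeping that time, changing the temperature to north-east's takes the share from 97.6 % to 19.5 %, while changing the amount of Q to north-east's leaves it at 97.6 %. Read as counts of lifetimes, east's share is 0.0943 and north-east's is 0.513, a ratio of 5.44, where the factor over the step from east to north-east gives 5.20.

    Z → D (k = 0.0100 s⁻¹, Ea = 78.0 kJ mol⁻¹)
    D → L (k = 4.50 × 10⁻⁵ s⁻¹, Ea = 188 kJ mol⁻¹)
    J → E (k = 0.00110 s⁻¹, Ea = 80.0 kJ mol⁻¹)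
    2 Q → G (k = 0.00960 M⁻¹ s⁻¹, Ea = 72.0 kJ mol⁻¹)
    Q + D → J + D, rate k5*[Q]^2*[D]/(1 + ([Q]/Kh5)^2) (0.0730 M, k = 1.90 × 10⁶ M⁻² s⁻¹, Ea = 12.0 kJ mol⁻¹)
    (constants at 30 °C)

For the neighbour, north run at 25 °C, the factor takes north-east's count down to 0.296 lifetimes, a share of 74.4 %. The computed flask gives 74.2 %.

(Readings and results are calculated on assumed constants; scatter was added.)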